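Two questions stand here: when the flask holds most target, and how much. I answer the second with one quantity and read the first from the shape of the runs.

| setting | red | green | flask |
|---|---|---|---|
| starting material | 0.20 M | 0.20 M | 0.20 M |
| coupling partner | 0.31 M | 0.48 M | 0.220 M |
| second substrate | 0.20 M | 0.20 M | 0.200 M |
| protic impurity | 0.060 M | 0.060 M | 0.0600 M |
| remark | run made earlier | run made earlier |  |
| time |  |  | 5.0 min |

| run | time / min | target / % |
|---|---|---|
| red | 0.667 | 9.4 |
| red | 0.833 | 11.3 |
| red | 1.33 | 12.9 |
| red | 1.50 | 13.5 |
| red | 2.00 | 14.1 |
| red | 3.00 | 14.1 |
| green | 0.667 | 14.7 |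
| green | 0.833 | 16.2 |
| green | 1.33 | 20.2 |
| green | 1.50 | 19.8 |
| green | 2.00 | 21.3 |
| green | 3.00 | 22.6 |

(each reading ± 0.5 percentage points)

1. time, not beyond 5.0 min, at which the flask holds most target
2. the amount of target, in percent of the starting material charged, at that time

- what was read earlier has a scatter of 0.5 percentage points, one standard deviation

The red run, nearer to this flask in partner charge than the green run, reads 14.1% at 2.00 min and 14.1% at 3.00 min, so I expect this flask to level off at about those times as well. The partner charge c_B is what differs between the runs, so I divide each last reading P by it. Two extreme flasks can be reckoned in the head.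

In the first extreme, the protic impurity, charged at c_H, takes no partner:

w = mean of P/c_B over red and green = 0.463 L mol⁻¹
w·c_B = 10.2% for this flask

In the second, the impurity takes its whole charge, one partner each, and the rest is usable partner:

u = mean of P/(c_B − c_H) over red and green = 0.551 L mol⁻¹
u·(c_B − c_H) = 8.82% for this flask

This u, the yield per usable partner, is the share of starting material that becomes target for each mole per litre of partner left usable. I assume one partner for each impurity and let the impurity take between nothing and its 0.0600 M, so my estimate for this flask lies between 8.82% and 10.2%.

The forecast gives 9% at 5 min, expecting the target to “then stay flat”.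

The flask gives 10.3% at 2.64 min, just above my upper extreme.

    coupling partner ⇌ dormant form (K = 11.0, k = 0.00840 s⁻¹)
    starting material + coupling partner ⇌ target (K = 3.40 L mol⁻¹, k = 0.0130 L mol⁻¹ s⁻¹)
    coupling partner + protic impurity → quenched reagent (k = 0.110 L mol⁻¹ s⁻¹)
    second substrate + coupling partner ⇌ second product (K = 2.80 L mol⁻¹, k = 0.0340 L mol⁻¹ s⁻¹)

At 5.00 min this flask holds 9.25% of target beside 0.0498 M of quenched reagent, and u times the partner charge less that amount gives 9.38%. The neighbouring flask with 0.50 M of starting material has the same partner and impurity charges; u, read at 0.20 M of starting material, gives 8.82% for it if the whole charge is quenched, and that flask's best is 9.01%.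

Readings and results were computed with made-up constants; noise was put on by code.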